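## Retrosynthetic overview

1. The target is the mono-seco acid of a C2-symmetric 6,6'-linked bis(chromanone lactone), so the last step is opening one of two equivalent γ-lactones.
2. The biaryl bond comes from ortho–ortho oxidative phenol coupling of the monomeric chromanone lactone.
3. Key step: the carbinol–CHMe bond and the whole γ-lactone are made in one operation by carbene-catalysed homoenolate annulation. The β-carbon of crotonaldehyde (normally electrophilic) attacks the formyl carbon of a 2-formylchromanone-2-carboxylate (also electrophilic).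
4. The formyl group comes from a 2-alkynyl group (semi-hydrogenation, ozonolysis). The quaternary C2 is set by enantioselective copper-catalysed alkynylation of the benzopyrylium ion from methyl 5-hydroxychromone-2-carboxylate.
5. Ring order: pyranone ring (chromone), then the C2 quaternary centre, then the γ-lactone (key step), then the biaryl, then one lactone opened.

Assumption: the free γ-hydroxy acid of the target is treated as isolable when kept cold and near pH 4–5; a pilot run settles the choice of ligand enantiomer for the copper–bis(oxazoline) catalyst; the sense of induction of the aminoindanol triazolium is taken as written, and the antipodal precatalyst is used if a pilot run shows the opposite sense.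

## Route

Step 1
Reactants: 1 2',6'-dihydroxyacetophenone; 2 dimethyl oxalate
Product: 4 methyl 5-hydroxy-4-oxo-4H-chromene-2-carboxylate, via diketo ester 3 (not isolated)
Conditions: NaOMe (4 equiv), 2 (3 equiv), MeOH, reflux; then conc. HCl, MeOH, reflux
Reagents that add atoms: none
Why: Crossed Claisen condensation of the methyl ketone enolate with the non-enolisable oxalate, then acid-catalysed cyclodehydration onto a phenol (chromone synthesis) builds the pyranone ring; no stereocentre is formed.

Step 2
Reactants: 4 methyl 5-hydroxy-4-oxo-4H-chromene-2-carboxylate; 5 phenylacetylene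
Product: 8 methyl (2S)-5-(tert-butyldimethylsilyloxy)-4-oxo-2-(phenylethynyl)chromane-2-carboxylate, via benzopyrylium triflate 6 (not isolated), via bis-silyl chromene 7 (not isolated)
Conditions: TBSOTf (2.3 equiv), 2,6-lutidine (1.1 equiv), CH2Cl2, 0 °C to rt; then CuI (10 mol%), 2,2'-(propane-2,2-diyl)bis(4-phenyl-4,5-dihydro-1,3-oxazole) (12 mol%, as a single enantiomer selected to give (2S)-7), iPr2NEt (1.5 equiv), 5 (1.5 equiv), toluene, −40 °C; then 1 M HCl, THF, 0 °C
Reagents that add atoms: tert-butyldimethylsilyl trifluoromethanesulfonate, CC(C)(C)[Si](C)(C)OS(=O)(=O)C(F)(F)F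
Why: The silyl triflate caps the 5-OH and turns the chromone into a 4-siloxybenzopyrylium ion, whose C2 is attacked by the chiral monovalent copper acetylide (catalytic enantioselective alkynylation of a benzopyrylium ion) with the bis(oxazoline) ligand shielding one face so that C2 is set as S; dilute acid then cleaves only the silyl enol ether and leaves the aryl silyl ether as a protecting group.

Step 3
Reactants: 8 methyl (2S)-5-(tert-butyldimethylsilyloxy)-4-oxo-2-(phenylethynyl)chromane-2-carboxylate
Product: 9 methyl (2S)-5-(tert-butyldimethylsilyloxy)-4-oxo-2-[(Z)-2-phenylethenyl]chromane-2-carboxylate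
Conditions: H2 (1 atm), Pd/CaCO3 poisoned with Pb(OAc)2, quinoline, EtOAc, rt
Reagents that add atoms: none
Why: Syn semi-hydrogenation over poisoned palladium (Lindlar reduction) stops at the cis-alkene and touches neither the aryl ketone nor the quaternary C2, so its configuration is carried through.

Step 4
Reactants: 9 methyl (2S)-5-(tert-butyldimethylsilyloxy)-4-oxo-2-[(Z)-2-phenylethenyl]chromane-2-carboxylate
Product: 10 methyl (2S)-5-(tert-butyldimethylsilyloxy)-2-formyl-4-oxochromane-2-carboxylate
Conditions: O3 (titrated to the first blue tint), CH2Cl2, −78 °C; then Me2S, −78 °C to rt; used crude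
Reagents that add atoms: ozone, [O-][O+]=O
Why: Ozonolysis with reductive work-up cleaves the styrenyl double bond much faster than the acylated, silylated arene, and the aldehyde formed has no α-hydrogen, so C2 cannot epimerise by enolisation.

Step 5
Reactants: 10 methyl (2S)-5-(tert-butyldimethylsilyloxy)-2-formyl-4-oxochromane-2-carboxylate; 11 (E)-crotonaldehyde
Product: 13 methyl (2S)-5-hydroxy-2-[(2R,3S)-3-methyl-5-oxooxolan-2-yl]-4-oxochromane-2-carboxylate, via silyl-protected lactone 12 (not isolated)
Conditions: 11 (3 equiv), (5aR,10bS)-5a,10b-dihydro-2-(2,4,6-trimethylphenyl)-4H,6H-indeno[2,1-b][1,2,4]triazolo[4,3-d][1,4]oxazinium chloride (15 mol%), iPr2NEt (20 mol%), 4 Å MS, THF, rt; then Et3N·3HF, 0 °C to rt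
Reagents that add atoms: none
Why: Carbene-catalysed homoenolate annulation of an enal with an aldehyde: the triazolylidene converts crotonaldehyde into its Breslow intermediate, whose β-carbon attacks the formyl carbon of 10, and the new alkoxide acylates itself on the acyl azolium to close the γ-lactone and release the catalyst; the cis relationship follows the usual cis preference of this annulation, the absolute sense at both new centres (carbinol R, CHMe S) is set by the chiral aminoindanol carbene because the groups flanking the formyl group (CO2Me and ring CH2) give little substrate bias, and 10 is too hindered to form its own Breslow intermediate, so it acts only as acceptor; buffered fluoride then removes the aryl silyl ether. The reaction type is known, but this substrate pairing (aliphatic enal with an α-quaternary α-aryloxy aldehyde) is an untested extension.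

Step 6
Reactants: 13 methyl (2S)-5-hydroxy-2-[(2R,3S)-3-methyl-5-oxooxolan-2-yl]-4-oxochromane-2-carboxylate (2 molecules)
Product: 14 dimethyl (2S,2'S)-5,5'-dihydroxy-2,2'-bis[(2R,3S)-3-methyl-5-oxooxolan-2-yl]-4,4'-dioxo-[6,6'-bichromane]-2,2'-dicarboxylate
Conditions: VOF3 (2.5 equiv), TFA/CH2Cl2 (1:4), 0 °C
Reagents that add atoms: none
Why: Oxidative phenol coupling mediated by pentavalent vanadium: the vanadium phenoxide is oxidised by one electron and couples inner-sphere at C6, the free position ortho to the metal-bound oxygen and para to the ring oxygen; the new axis carries only two ortho substituents, rotates freely and adds no stereo-element, and the stereocentres are untouched in acid.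

Step 7
Reactants: 14 dimethyl (2S,2'S)-5,5'-dihydroxy-2,2'-bis[(2R,3S)-3-methyl-5-oxooxolan-2-yl]-4,4'-dioxo-[6,6'-bichromane]-2,2'-dicarboxylate
Product: 15 (3S,4R)-4-hydroxy-4-[(2S)-5-hydroxy-6-{(2S)-5-hydroxy-2-(methoxycarbonyl)-2-[(2R,3S)-3-methyl-5-oxooxolan-2-yl]-4-oxochroman-6-yl}-2-(methoxycarbonyl)-4-oxochroman-2-yl]-3-methylbutanoic acid
Conditions: LiOH·H2O (3.0 equiv), THF/H2O (3:1), 0 °C, about 1 h; 0.5 M HCl to pH 4–5 at 0 °C; cold reverse-phase chromatography; recovered 14 recycled
Reagents that add atoms: lithium hydroxide, [Li+].[OH-]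
Why: Chemoselective saponification: two equivalents deprotonate the phenols (which also lowers C3–H acidity and protects C2 against retro-oxa-Michael epimerisation), and the third opens one unhindered γ-lactone by acyl–oxygen cleavage much faster than the neopentyl-type methyl esters; the two lactones are equivalent by symmetry, so the mono-acid is a single compound, no stereocentre is touched, and cold work-up near pH 4–5 avoids relactonisation.

## Compound list

1 | 2',6'-dihydroxyacetophenone | CC(=O)c1c(O)cccc1O | starting material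
2 | dimethyl oxalate | COC(=O)C(=O)OC | starting material
3 | methyl 4-(2,6-dihydroxyphenyl)-2,4-dioxobutanoate (formed as its sodium enolate) | COC(=O)C(=O)CC(=O)c1c(O)cccc1O | intermediate
4 | methyl 5-hydroxy-4-oxo-4H-chromene-2-carboxylate | COC(=O)c1cc(=O)c2c(O)cccc2o1 | intermediate
5 | phenylacetylene | C#Cc1ccccc1 | starting material
6 | 4,5-bis(tert-butyldimethylsilyloxy)-2-(methoxycarbonyl)chromenylium trifluoromethanesulfonate | COC(=O)c1cc(O[Si](C)(C)C(C)(C)C)c2c(O[Si](C)(C)C(C)(C)C)cccc2[o+]1.[O-]S(=O)(=O)C(F)(F)F | intermediate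
7 | methyl (2S)-4,5-bis(tert-butyldimethylsilyloxy)-2-(phenylethynyl)-2H-chromene-2-carboxylate | COC(=O)[C@@]1(C#Cc2ccccc2)C=C(O[Si](C)(C)C(C)(C)C)c2c(O[Si](C)(C)C(C)(C)C)cccc2O1 | intermediate
8 | methyl (2S)-5-(tert-butyldimethylsilyloxy)-4-oxo-2-(phenylethynyl)chromane-2-carboxylate | COC(=O)[C@@]1(C#Cc2ccccc2)CC(=O)c2c(O[Si](C)(C)C(C)(C)C)cccc2O1 | intermediate
9 | methyl (2S)-5-(tert-butyldimethylsilyloxy)-4-oxo-2-[(Z)-2-phenylethenyl]chromane-2-carboxylate | COC(=O)[C@@]1(/C=C\c2ccccc2)CC(=O)c2c(O[Si](C)(C)C(C)(C)C)cccc2O1 | intermediate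
10 | methyl (2S)-5-(tert-butyldimethylsilyloxy)-2-formyl-4-oxochromane-2-carboxylate | COC(=O)[C@@]1(C=O)CC(=O)c2c(O[Si](C)(C)C(C)(C)C)cccc2O1 | intermediate
11 | (E)-crotonaldehyde | C/C=C/C=O | starting material
12 | methyl (2S)-5-(tert-butyldimethylsilyloxy)-2-[(2R,3S)-3-methyl-5-oxooxolan-2-yl]-4-oxochromane-2-carboxylate | COC(=O)[C@@]1([C@@H]2OC(=O)C[C@@H]2C)CC(=O)c2c(O[Si](C)(C)C(C)(C)C)cccc2O1 | intermediate
13 | methyl (2S)-5-hydroxy-2-[(2R,3S)-3-methyl-5-oxooxolan-2-yl]-4-oxochromane-2-carboxylate | COC(=O)[C@@]1([C@@H]2OC(=O)C[C@@H]2C)CC(=O)c2c(O)cccc2O1 | intermediate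
14 | dimethyl (2S,2'S)-5,5'-dihydroxy-2,2'-bis[(2R,3S)-3-methyl-5-oxooxolan-2-yl]-4,4'-dioxo-[6,6'-bichromane]-2,2'-dicarboxylate | COC(=O)[C@@]1([C@@H]2OC(=O)C[C@@H]2C)CC(=O)c2c(ccc(-c3ccc4c(c3O)C(=O)C[C@@](C(=O)OC)([C@@H]3OC(=O)C[C@@H]3C)O4)c2O)O1 | intermediate
15 | (3S,4R)-4-hydroxy-4-[(2S)-5-hydroxy-6-{(2S)-5-hydroxy-2-(methoxycarbonyl)-2-[(2R,3S)-3-methyl-5-oxooxolan-2-yl]-4-oxochroman-6-yl}-2-(methoxycarbonyl)-4-oxochroman-2-yl]-3-methylbutanoic acid | COC(=O)[C@@]1([C@H](O)[C@@H](C)CC(=O)O)CC(=O)c2c(ccc(-c3ccc4c(c3O)C(=O)C[C@@](C(=O)OC)([C@@H]3OC(=O)C[C@@H]3C)O4)c2O)O1 | target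

## Step count and risks

Total step count: 7. Longest linear sequence: 7 steps (1 to 15); the route is fully linear, with 2, 5 and 11 added as single reagents.

The three steps most likely to fail:

**Step 5 (homoenolate annulation).** The risks are low reactivity of the aliphatic enal, a poor cis/trans or facial ratio on the hindered aldehyde, carbene-induced loss of the α-aryloxy group, and base-induced retro-oxa-Michael erosion at C2. The fallback sets out from 10 and comes back to the route at 12. Crotylboration of 10 with (Z)-crotyl-B(Ipc)2 (from cis-2-butene, n-BuLi/KOt-Bu, (Ipc)2BOMe and BF3·OEt2; the Ipc antipode that gives the 1R,2S adduct; THF, −78 °C; ethanolamine work-up) goes through a closed chair transition state to the syn homoallylic alcohol methyl (2S)-5-(tert-butyldimethylsilyloxy)-2-[(1R,2S)-1-hydroxy-2-methylbut-3-en-1-yl]-4-oxochromane-2-carboxylate F1. Hydroboration of the terminal alkene with 9-BBN (THF, 0 °C) and oxidation with NaBO3·4H2O gives the diol methyl (2S)-5-(tert-butyldimethylsilyloxy)-2-[(1R,2S)-1,4-dihydroxy-2-methylbutyl]-4-oxochromane-2-carboxylate F2. TEMPO/PhI(OAc)2 (CH2Cl2, rt) oxidises the primary alcohol and then the lactol, closing the cis-lactone 12, which is desilylated with Et3N·3HF as in step 5.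

**Step 6 (oxidative dimerisation).** The risks are competing ortho–para (6,8') coupling, over-oxidation and low conversion of the deactivated, chelated phenol. The fallback sets out from 13 and comes back at 14. Amine-directed ortho-bromination (NBS, catalytic iPr2NH, CH2Cl2, 0 °C) gives methyl (2S)-6-bromo-5-hydroxy-2-[(2R,3S)-3-methyl-5-oxooxolan-2-yl]-4-oxochromane-2-carboxylate F3. Stannylation with Me3SnSnMe3 and Pd(PPh3)4 (zerovalent palladium, toluene, 100 °C) gives methyl (2S)-5-hydroxy-2-[(2R,3S)-3-methyl-5-oxooxolan-2-yl]-4-oxo-6-(trimethylstannyl)chromane-2-carboxylate F4. Oxidative homocoupling of the aryl stannane with CuCl in DMA under air at rt then fixes the 6,6' bond and gives 14.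

**Step 7 (mono-opening).** The risks are the statistical mixture of unreacted 14, mono-acid and di-acid, partial methyl ester hydrolysis, and relactonisation on acidification. The fallback sets out from 14 and comes back at 15. Both lactones are opened with excess LiOH (4.5 equiv, THF/H2O, 0 °C) to the bis(hydroxy acid) (3S,3'S,4R,4'R)-4,4'-[(2S,2'S)-5,5'-dihydroxy-2,2'-bis(methoxycarbonyl)-4,4'-dioxo-[6,6'-bichromane]-2,2'-diyl]bis(4-hydroxy-3-methylbutanoic acid) F5. F5 is then allowed to relactonise once under mild acid (pyridinium p-toluenesulfonate, THF, 0 °C to rt, followed by HPLC) and the reaction is stopped near half conversion to give 15; any 14 formed is recycled.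

## Further compounds

F1 | step 5 | methyl (2S)-5-(tert-butyldimethylsilyloxy)-2-[(1R,2S)-1-hydroxy-2-methylbut-3-en-1-yl]-4-oxochromane-2-carboxylate | COC(=O)[C@@]1([C@H](O)[C@@H](C)C=C)CC(=O)c2c(O[Si](C)(C)C(C)(C)C)cccc2O1
F2 | step 5 | methyl (2S)-5-(tert-butyldimethylsilyloxy)-2-[(1R,2S)-1,4-dihydroxy-2-methylbutyl]-4-oxochromane-2-carboxylate | COC(=O)[C@@]1([C@H](O)[C@@H](C)CCO)CC(=O)c2c(O[Si](C)(C)C(C)(C)C)cccc2O1
F3 | step 6 | methyl (2S)-6-bromo-5-hydroxy-2-[(2R,3S)-3-methyl-5-oxooxolan-2-yl]-4-oxochromane-2-carboxylate | COC(=O)[C@@]1([C@@H]2OC(=O)C[C@@H]2C)CC(=O)c2c(ccc(Br)c2O)O1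
F4 | step 6 | methyl (2S)-5-hydroxy-2-[(2R,3S)-3-methyl-5-oxooxolan-2-yl]-4-oxo-6-(trimethylstannyl)chromane-2-carboxylate | COC(=O)[C@@]1([C@@H]2OC(=O)C[C@@H]2C)CC(=O)c2c(ccc([Sn](C)(C)C)c2O)O1
F5 | step 7 | (3S,3'S,4R,4'R)-4,4'-[(2S,2'S)-5,5'-dihydroxy-2,2'-bis(methoxycarbonyl)-4,4'-dioxo-[6,6'-bichromane]-2,2'-diyl]bis(4-hydroxy-3-methylbutanoic acid) | COC(=O)[C@@]1([C@H](O)[C@@H](C)CC(=O)O)CC(=O)c2c(ccc(-c3ccc4c(c3O)C(=O)C[C@@](C(=O)OC)([C@H](O)[C@@H](C)CC(=O)O)O4)c2O)O1
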